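The numbers in the tables are calculated for an exercise; scatter was added.

| flask | substrate | partner | remark | time |
|---|---|---|---|---|
| elm | 0.050 M | 0.0475 M | run made earlier |  |
| larch | 0.025 M | 0.0475 M | run made earlier |  |
| ash | 0.10 M | 0.0475 M | run made earlier |  |
| maple | 0.050 M | 0.024 M | run made earlier |  |
| dawn | 0.050 M (fed, over 15 min) | 0.0475 M | all else is in the flask from the start; the feed brings no volume worth counting | 20 min |
| noon | 0.050 M | 0.0475 M | everything together at the start | 20 min |
| dusk | 0.050 M (in portions, 3, over 15 min) | 0.0475 M | first portion at the start, last at 15 min | 20 min |
| spring | 0.050 M | 0.0475 M (fed, over 15 min) | all else is in the flask from the start; the feed brings no volume worth counting | 20 min |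

| run | time / min | target / % |
|---|---|---|
| elm | 2.50 | 18.6 |
| elm | 5.00 | 22.4 |
| elm | 8.00 | 25.8 |
| elm | 10.0 | 24.9 |
| elm | 12.0 | 26.0 |
| larch | 2.00 | 13.6 |
| larch | 6.00 | 22.3 |
| larch | 12.0 | 24.3 |
| larch | 15.0 | 23.5 |
| larch | 25.0 | 26.3 |
| ash | 2.00 | 16.0 |
| ash | 4.00 | 21.0 |
| ash | 6.00 | 25.2 |
| ash | 12.0 | 29.5 |
| ash | 25.0 | 32.6 |
| maple | 2.00 | 14.6 |
| maple | 6.00 | 28.2 |
| maple | 12.0 | 34.5 |
| maple | 15.0 | 35.4 |
| maple | 25.0 | 35.9 |

(standard deviation of a reading: 1 percentage point)

- percent here means substrate units held: one idle adduct counts as two
- what is said of target includes idle adduct
- candidate steps: partner + intermediate A -> intermediate B; substrate + partner -> side product A; intermediate B -> side product B; substrate -> target; substrate + target <-> idle adduct; target <-> isomer of the product; substrate + partner <-> intermediate A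
- in an amount of target, one idle adduct counts as one target

* which flask leads in amount of target, in percent of the substrate charged ("all alike" within 1.5 percentage points) (dawn / noon / dusk / spring / all alike)
* how much target is there at the end, in percent of the substrate charged: dawn
* how much target is there at the end, in percent of the substrate charged: noon
* how much target is there at the end, in percent of the substrate charged: dusk
* how much target is there at the end, in percent of the substrate charged: spring

- I planned to read every flask at 20 min, so I kept books on the substrate charged at the point where the target readings flatten: elm's readings from 8.00 min on average 25.6 %, and maple's from 15.0 min on 35.6 %.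
- I assumed that substrate makes target on its own and that its loss to partner is pseudo-first-order at fixed partner. So I took the inverse of the target share as a straight line in starting partner, drawn through elm and maple.
- That line gives the crossing partner, 0.0356 M: the partner level at which the target share falls to half the line's ceiling of 59.7 %. Elm starts above it and maple below it.
- By this line, elm's ledger closes so: 25.6 % target, 34.1 % taken by partner, and 40.3 % outside the ceiling.
- Larch, with half of elm's substrate, read 26.3 % at its last reading, close to elm's 25.6 %, so I put no substrate term in the rule at or below elm's charge. Ash, at 0.10 M, read 32.6 % at its last reading, which the rule, drawn at elm's charge, does not cover.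
- Dawn, noon and dusk start with the full partner, 0.0475 M, above the crossing, so I read them near elm. Spring's steady feed puts in, averaged over its 15 min, half its charge, 0.0238 M, which is below the crossing, and with that level the rule gave me 35.8 %.
- The forecast named spring, with 26.5 % for dawn, 26.5 % for noon, 26 % for dusk and 42 % for spring, on the ground that “Feeding partner keeps partner low while substrate is present”. Its spring figure stood above mine.
- Dawn gave 25.7 %, noon 27.2 %, dusk 24.9 % and spring 36.9 %, so spring led, and the forecast's spring figure was 5.1 percentage points high.
- Over the first 15 min, mean partner was 0.0176 M in spring and 0.0288 M in noon, both below the crossing of 0.0356 M.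

    partner + intermediate A → intermediate B (k = 0.310 L mol⁻¹ min⁻¹)
    substrate + partner → side product A (k = 1.42 L mol⁻¹ min⁻¹)
    intermediate B → side product B (k = 0.236 min⁻¹)
    substrate → target (k = 0.104 min⁻¹)
    substrate + target ⇌ idle adduct, settled at all times (K = 6.40 L mol⁻¹)
    target ⇌ isomer of the product (K = 0.990, k = 0.140 min⁻¹)
    substrate + partner ⇌ intermediate A (K = 56.7 L mol⁻¹, k = 2.35 L mol⁻¹ min⁻¹)

- The neighbour of spring charged with 0.020 M of substrate had the same partner feed, so the rule with the same crossing gave 35.8 %, and that flask stood at 35.6 %.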